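**Plan**
Feature: in 29 the ring D oxygen is bound to C3, β to the C1 ketone of ring C. H8 (α to the ring B lactone carbonyl C7) and the carboxyl carbon C15 of the acrylic acid on C13 of ring A are what remains when the C8–C15 bond of a bicyclo[3.2.1]octane β-keto lactone is severed. Both motifs fold back into one compound, 27.
Cuts: O–C3 is opened and C8–C15 re-joined (29 → 27). Then follow C13–C16 (vinyl radical), C8–C15 (enolate alkylation), C9–C11 and C8–C14 (Diels–Alder), O–C7 (lactonisation), C9–C10 (Michael), C10–C20 (Claisen) and C5–C6 (conjugate vinylation).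
Forward: ring C is bought and kept from step 2 on as an enone without acidic hydrogens. Ring B, ring A and the five-membered carbocycle follow in that order. Ring D closes last, in the operation that opens the carbocycle.
Stereochemistry: C5 comes from rhodium/(R)-BINAP catalysis, C10 from Michael attack anti to the C6 arm, and C9 from diene approach past the flat C1 carbonyl. Quaternary C8 comes from alkylation syn to H9, C13 and C3 from tether geometry, and H8 from kinetic protonation.

Key step: step 17

Remark: ent-kaurane atom numbers and the ring letters A (cyclohexane), B (δ-lactone), C (cyclohexenone or cyclohexanone) and D (tetrahydrofuran) are used throughout. TBS = tert-butyldimethylsilyl. Compounds 15, 16, 21 and 25 are carried as epimer mixtures at C8 or C15, centres that the next step flattens.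

Step 1
Reactants: 1 4,4-dimethylcyclohex-2-en-1-one
Product: 2 4,4-dimethylcyclohexa-2,5-dien-1-one
Conditions: DDQ, 1,4-dioxane, reflux
Reagents that add atoms: none
Why: Quinone dehydrogenation of an enone by way of its dienol should introduce the second ring alkene, and the quaternary C4 rules out aromatisation under these neutral conditions.

Step 2
Reactants: 2 4,4-dimethylcyclohexa-2,5-dien-1-one; 3 potassium vinyltrifluoroborate
Product: 4 (R)-4,4-dimethyl-5-vinylcyclohex-2-en-1-one
Conditions: [Rh(cod)2]BF4 (3 mol %), (R)-BINAP (3.3 mol %), Et3N, toluene/H2O, 60 °C, 2 in slight excess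
Reagents that add atoms: potassium vinyltrifluoroborate (3), C=C[B-](F)(F)F.[K+]
Why: Hayashi–Miyaura-type asymmetric 1,4-addition of an alkenyltrifluoroborate, in which the vinylrhodium–(R)-BINAP species should insert one of the two equivalent enone units from the face this ligand selects in cyclohexenones, setting C5 as (R), while limiting 3 and the added crowding beside C4 hold back a second addition.

Step 3
Reactants: 4 (R)-4,4-dimethyl-5-vinylcyclohex-2-en-1-one
Product: 6 (S)-5-(hydroxymethyl)-4,4-dimethylcyclohex-2-en-1-one, via keto aldehyde 5 (not isolated)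
Conditions: O3, CH2Cl2/MeOH, −78 °C; Me2S; then NaBH4, −78 °C; pH 7 buffer
Reagents that add atoms: ozone, [O-][O+]=O
Why: Ozonolysis should take the electron-rich vinyl group ahead of the electron-poor enone, and borohydride at −78 °C reduces an aldehyde much faster than a conjugated ketone, so C6 reaches the alcohol level before the α-centre C5 can epimerise.

Step 4
Reactants: 6 (S)-5-(hydroxymethyl)-4,4-dimethylcyclohex-2-en-1-one
Product: 7 (S)-5-{[(tert-butyldimethylsilyl)oxy]methyl}-4,4-dimethylcyclohex-2-en-1-one
Conditions: TBSCl, imidazole, DMF, 0 °C → rt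
Reagents that add atoms: tert-butyldimethylsilyl chloride, C[Si](C)(Cl)C(C)(C)C
Why: Standard silylation of a primary alcohol under weakly basic conditions masks the C6 hydroxyl so that it cannot add to C3 before the last step.

Step 5
Reactants: 7 (S)-5-{[(tert-butyldimethylsilyl)oxy]methyl}-4,4-dimethylcyclohex-2-en-1-one; 8 ethyl formate
Product: 9 (5R,6Z)-5-{[(tert-butyldimethylsilyl)oxy]methyl}-6-(hydroxymethylidene)-4,4-dimethylcyclohex-2-en-1-one
Conditions: NaH, EtOH (cat.), THF, 0 °C → rt; AcOH
Reagents that add atoms: ethyl formate (8), CCOC=O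
Why: Crossed Claisen condensation, in which C10 is the only enolisable carbon of 7 because C4 blocks the γ-position, so formylation can only deliver C20 there and the product rests as its chelated enol.

Step 6
Reactants: 10 diallyl malonate; 11 formaldehyde (as paraformaldehyde)
Product: 12 diallyl 2-methylidenemalonate
Conditions: (CH2O)n, Cu(OAc)2 (cat.), KOAc (cat.), AcOH, 95 °C; distillation
Reagents that add atoms: formaldehyde (11), C=O
Why: Knoevenagel condensation of a malonate with formaldehyde followed by distillation is the standard access to monomeric methylidenemalonates, which are used at once.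

Step 7
Reactants: 9 (5R,6Z)-hydroxymethylidene enone; 12 diallyl 2-methylidenemalonate
Product: 13 diallyl 2-{[(1S,2R)-2-{[(tert-butyldimethylsilyl)oxy]methyl}-1-formyl-3,3-dimethyl-6-oxocyclohex-4-en-1-yl]methyl}malonate
Conditions: Et3N (10 mol %), CH2Cl2, −20 → 0 °C, slow addition of 12
Reagents that add atoms: diallyl 2-methylidenemalonate (12), C=C(C(=O)OCC=C)C(=O)OCC=C
Why: Michael addition of a β-keto aldehyde to a doubly activated acceptor forms C9–C10 under catalytic base, and because allylic strain against the fully substituted C10 turns the C6 arm axial the acceptor should enter on the opposite face, setting quaternary C10 as (S) with C9 trans and the formyl carbon C20 cis to that arm.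

Step 8
Reactants: 13 keto aldehyde malonate (5R,10S)
Product: 15 allyl (6S,11R)-11-{[(tert-butyldimethylsilyl)oxy]methyl}-10,10-dimethyl-3,7-dioxo-2-oxaspiro[5.5]undec-8-ene-4-carboxylate (C8 epimers), via hydroxy malonate 14 (not isolated)
Conditions: NaBH4, CH2Cl2/MeOH, −78 °C; pH 7 buffer; then PPTS (cat.), toluene, 60 °C
Reagents that add atoms: none
Why: Chemoselective borohydride reduction of the aldehyde beside the hindered enone and the esters is followed by acid-catalysed lactonisation of the C20 alcohol onto one malonate ester, which closes ring B and traps the β-hydroxy ketone before retro-aldol loss of C20.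

Step 9
Reactants: 15 spirolactone allyl ester (5R,10S)
Product: 17 allyl (6S,11R)-11-{[(tert-butyldimethylsilyl)oxy]methyl}-10,10-dimethyl-3,7-dioxo-2-oxaspiro[5.5]undeca-4,8-diene-4-carboxylate, via selenide 16 (not isolated)
Conditions: NaH, THF, 0 °C; PhSeCl, −78 °C; then H2O2 (30 %), CH2Cl2, 0 °C
Reagents that add atoms: none
Why: α-Selenenylation of the malonate-type anion and selenoxide syn-elimination, the usual route to 2-alkoxycarbonyl enones and enoates, should place the C8=C9 alkene in ring B since only C9 offers β-hydrogens.

Step 10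
Reactants: 17 doubly activated spiro dienophile (5R,10S); 18 buta-1,3-diene
Product: 19 Diels–Alder adduct (5R,8S,9S,10S): ring A as a C12=C13 cyclohexene cis-fused to ring B; CO2allyl (C15) on C8 syn to H9; 6-OTBS; C1 enone
Conditions: 18 (excess), ZnCl2 (1 M in Et2O), CH2Cl2, 0 °C → rt, sealed tube
Reagents that add atoms: buta-1,3-diene (18), C=CC=C
Why: Lewis acid promoted Diels–Alder reaction of a chelated alkylidene-malonate-type dienophile, a class that accepts butadiene even beside a quaternary carbon, forms C9–C11 and C8–C14 suprafacially, and the diene should pass the flat C1 carbonyl rather than C5 with its silyloxymethyl arm and gem-dimethyl neighbour, which sets C9 as (S) while the singly activated, equally hindered ring C enone stays out.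

Step 11
Reactants: 19 Diels–Alder adduct
Product: 21 tricyclic lactone (5R,9R,10S; C8 epimers) with hydrogen on C8, via malonic half-acid 20 (not isolated)
Conditions: Pd(PPh3)4 (5 mol %), morpholine, THF, rt; citric acid wash; then DMF, 120 °C
Reagents that add atoms: none
Why: Tsuji–Trost deallylation with zerovalent palladium and an amine scavenger frees the malonic half-acid under neutral conditions and heating expels CO2, so the activating group leaves without touching silyl ether, enone or lactone, and the C8 epimer composition is irrelevant.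

Step 12
Reactants: 21 tricyclic lactone; 22 2,3-dibromoprop-1-ene
Product: 23 8-(2-bromoallyl) lactone (5R,8R,9S,10S) with C15 syn to H9
Conditions: KN(SiMe3)2, THF/DMPU, −78 °C; 22, −78 → −30 °C
Reagents that add atoms: 2,3-dibromoprop-1-ene (22), C=C(Br)CBr
Why: Alkylation of the ring-fusion lactone enolate, possible because the ring C enone has no acidic hydrogen, should occur on the face that carries H9 since the other face is covered by the pseudoaxial C1 carbon and the axial hydrogens of ring A, as is usual for fused enolates that give cis-fused products, and this sets quaternary C8 as (R).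

Step 13
Reactants: 23 8-(2-bromoallyl) lactone
Product: 24 6-OTBS-1-oxo-6,7-seco-ent-kaura-2,16-dien-7,20-olide (5R,8R,9S,10S,13R)
Conditions: Bu3SnH, AIBN, PhH (0.02 M), 80 °C
Reagents that add atoms: none
Why: Tin hydride mediated 5-exo-trig vinyl radical cyclisation forms C13–C16, the two-atom tether from C8 reaches C13 only on the face of ring A where C15 stands so C13 is set as (R), and a moderate stannane concentration should capture the C12 radical before it rearranges to the bicyclo[2.2.2]octane.

Step 14
Reactants: 24 exo-methylene tetracycle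
Product: 25 15-hydroxy derivative of 24 (5R,8S,9S,10S,13R; C15 epimers)
Conditions: SeO2 (0.5 equiv), t-BuOOH, CH2Cl2, rt
Reagents that add atoms: selenium dioxide, O=[Se]=O (oxygen carrier); tert-butyl hydroperoxide, CC(C)(C)OO (terminal oxygen source)
Why: SeO2 allylic oxidation (ene reaction then [2,3]-sigmatropic shift) can only strike C15, because the other allylic carbon C13 is a bridgehead and ring C has no allylic hydrogen.

Step 15
Reactants: 25 15-hydroxy tetracycle
Product: 26 6-OTBS-1,15-dioxo-6,7-seco-ent-kaura-2,16-dien-7,20-olide (5R,8S,9S,10S,13R)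
Conditions: DMP, CH2Cl2, rt
Reagents that add atoms: none
Why: Dess–Martin oxidation turns the allylic alcohol into the exo-methylene ketone under neutral conditions that spare the non-enolisable β-keto lactone so formed.

Step 16
Reactants: 26 silyl-protected dione
Product: 27 6-hydroxy-1,15-dioxo-6,7-seco-ent-kaura-2,16-dien-7,20-olide (5R,8S,9S,10S,13R)
Conditions: HF·pyridine, pyridine, THF, 0 °C
Reagents that add atoms: none
Why: Fluoride-driven cleavage of the primary silyl ether in a pyridine-buffered acidic medium should free the C6 hydroxyl without supplying the base that ring D closure and cleavage of the β-keto lactone need.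

Step 17
Reactants: 27 6-hydroxy-1,15-dioxo-6,7-seco-ent-kaura-2,16-dien-7,20-olide
Product: 29 target CNP0268721.2 (3R,5R,8S,9R,10S,13R), via oxa-bridged keto lactone 28 (not isolated)
Conditions: LiOH (3 equiv), THF/H2O (3:1), 0 °C; then 1 M HCl to pH 2, rt
Reagents that add atoms: lithium hydroxide, [Li+].[OH-]
Why: Base turns the C6 hydroxyl into an alkoxide that adds to C3 of the C1 enone (intramolecular oxa-Michael addition, 5-exo-trig closure of ring D) to give 28, and hydroxide then adds to the C15 carbonyl, whose tetrahedral adduct collapses by breaking C8–C15 (retro-Claisen cleavage), releasing the ring B lactone enolate and an acrylic acid that is deprotonated at once and so takes the cleavage out of equilibrium. The closest known reaction types are the hydroxide cleavage of α,α-disubstituted, non-enolisable β-keto esters and the base-induced cyclisation of hydroxy enones to oxa-bridged ketones. C3 becomes (R) through the tether, because the oxygen on the axial C6 arm of C5 can only meet the enone face on which that arm stands. C8 becomes (S) through kinetic protonation of an enolate that is exocyclic to ring A, the proton arriving along the equatorial direction on the face that C15 has just left and away from the pseudoaxial C1 carbon, which places H8 on the same face of ring A as H9 and the acrylic acid substituent and leaves C7 axial. The selectivity needed is attack at C15 ahead of C7 and C17, and the substrate provides it since C15 is a strained bridged ketone, C7 is screened by quaternary C8 and a hydroxy acid formed there simply re-lactonises on acidification (its decarboxylation would need a bridgehead enol), and addition at C17 is reversible and is drained by the cleavage. Low temperature and short contact keep the new lactone α-centre from equilibrating and a transiently freed C20 hydroxymethyl ketone from retro-aldol loss.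

**Compound list**
1 | 4,4-dimethylcyclohex-2-en-1-one | CC1(C)CCC(=O)C=C1 | starting material
2 | 4,4-dimethylcyclohexa-2,5-dien-1-one | CC1(C)C=CC(=O)C=C1 | intermediate
3 | potassium vinyltrifluoroborate | C=C[B-](F)(F)F.[K+] | starting material
4 | (R)-4,4-dimethyl-5-vinylcyclohex-2-en-1-one | O=C1C=CC(C)(C)[C@@H](C=C)C1 | intermediate
5 | (S)-2,2-dimethyl-5-oxocyclohex-3-ene-1-carbaldehyde | O=C1C=CC(C)(C)[C@@H](C=O)C1 | intermediate
6 | (S)-5-(hydroxymethyl)-4,4-dimethylcyclohex-2-en-1-one | O=C1C=CC(C)(C)[C@@H](CO)C1 | intermediate
7 | (S)-5-{[(tert-butyldimethylsilyl)oxy]methyl}-4,4-dimethylcyclohex-2-en-1-one | O=C1C=CC(C)(C)[C@@H](CO[Si](C)(C)C(C)(C)C)C1 | intermediate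
8 | ethyl formate | CCOC=O | starting material
9 | (5R,6Z)-5-{[(tert-butyldimethylsilyl)oxy]methyl}-6-(hydroxymethylidene)-4,4-dimethylcyclohex-2-en-1-one | O/C=C1\C(=O)C=CC(C)(C)[C@H]1CO[Si](C)(C)C(C)(C)C | intermediate
10 | diallyl malonate | C=CCOC(=O)CC(=O)OCC=C | starting material
11 | formaldehyde (as paraformaldehyde) | C=O | starting material
12 | diallyl 2-methylidenemalonate | C=C(C(=O)OCC=C)C(=O)OCC=C | intermediate
13 | diallyl 2-{[(1S,2R)-2-{[(tert-butyldimethylsilyl)oxy]methyl}-1-formyl-3,3-dimethyl-6-oxocyclohex-4-en-1-yl]methyl}malonate (C20 formyl cis, C9 trans to the C6 arm) | O=C[C@@]1(CC(C(=O)OCC=C)C(=O)OCC=C)C(=O)C=CC(C)(C)[C@H]1CO[Si](C)(C)C(C)(C)C | intermediate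
14 | the 1-(hydroxymethyl) analogue of 13 (5R,10S) | OC[C@@]1(CC(C(=O)OCC=C)C(=O)OCC=C)C(=O)C=CC(C)(C)[C@H]1CO[Si](C)(C)C(C)(C)C | intermediate
15 | allyl (6S,11R)-11-{[(tert-butyldimethylsilyl)oxy]methyl}-10,10-dimethyl-3,7-dioxo-2-oxaspiro[5.5]undec-8-ene-4-carboxylate (C8 epimers) | C=CCOC(=O)C1C[C@]2(COC1=O)C(=O)C=CC(C)(C)[C@H]2CO[Si](C)(C)C(C)(C)C | intermediate
16 | 4-(phenylselanyl) derivative of 15 (selenium on C8) | C=CCOC(=O)C1([Se]c3ccccc3)C[C@]2(COC1=O)C(=O)C=CC(C)(C)[C@H]2CO[Si](C)(C)C(C)(C)C | intermediate
17 | allyl (6S,11R)-11-{[(tert-butyldimethylsilyl)oxy]methyl}-10,10-dimethyl-3,7-dioxo-2-oxaspiro[5.5]undeca-4,8-diene-4-carboxylate | C=CCOC(=O)C1=C[C@]2(COC1=O)C(=O)C=CC(C)(C)[C@H]2CO[Si](C)(C)C(C)(C)C | intermediate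
18 | buta-1,3-diene | C=CC=C | starting material
19 | Diels–Alder adduct (5R,8S,9S,10S): C12=C13 cyclohexene (ring A) cis-fused to ring B, CO2allyl on C8 syn to H9, 6-OTBS, C1 enone | C1C=CC[C@@H]2[C@@]1(C(=O)OCC=C)C(=O)OC[C@]21C(=O)C=CC(C)(C)[C@H]1CO[Si](C)(C)C(C)(C)C | intermediate
20 | carboxylic acid from 19 (CO2H on C8) | C1C=CC[C@@H]2[C@@]1(C(=O)O)C(=O)OC[C@]21C(=O)C=CC(C)(C)[C@H]1CO[Si](C)(C)C(C)(C)C | intermediate
21 | tricyclic lactone (5R,9R,10S; C8 epimers), hydrogen on C8 | C1C=CC[C@@H]2C1C(=O)OC[C@]21C(=O)C=CC(C)(C)[C@H]1CO[Si](C)(C)C(C)(C)C | intermediate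
22 | 2,3-dibromoprop-1-ene | C=C(Br)CBr | starting material
23 | 8-(2-bromoallyl) lactone (5R,8R,9S,10S), C15 syn to H9 | C1C=CC[C@@H]2[C@@]1(CC(Br)=C)C(=O)OC[C@]21C(=O)C=CC(C)(C)[C@H]1CO[Si](C)(C)C(C)(C)C | intermediate
24 | 6-OTBS-1-oxo-6,7-seco-ent-kaura-2,16-dien-7,20-olide (5R,8R,9S,10S,13R) | C=C(C3)[C@@H]1CC[C@@H]2[C@]3(C1)C(=O)OC[C@]21C(=O)C=CC(C)(C)[C@H]1CO[Si](C)(C)C(C)(C)C | intermediate
25 | 15-hydroxy derivative of 24 (C15 epimers) | C=C(C3O)[C@@H]1CC[C@@H]2[C@]3(C1)C(=O)OC[C@]21C(=O)C=CC(C)(C)[C@H]1CO[Si](C)(C)C(C)(C)C | intermediate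
26 | 6-OTBS-1,15-dioxo-6,7-seco-ent-kaura-2,16-dien-7,20-olide (5R,8S,9S,10S,13R) | C=C(C3=O)[C@@H]1CC[C@@H]2[C@]3(C1)C(=O)OC[C@]21C(=O)C=CC(C)(C)[C@H]1CO[Si](C)(C)C(C)(C)C | intermediate
27 | 6-hydroxy-1,15-dioxo-6,7-seco-ent-kaura-2,16-dien-7,20-olide (5R,8S,9S,10S,13R) | C=C(C3=O)[C@@H]1CC[C@@H]2[C@]3(C1)C(=O)OC[C@]21C(=O)C=CC(C)(C)[C@H]1CO | intermediate
28 | 3,6-epoxy-1,15-dioxo-6,7-seco-ent-kaur-16-en-7,20-olide (3R,5R,8S,9S,10S,13R) | C=C(C3=O)[C@@H]1CC[C@@H]2[C@]3(C1)C(=O)OC[C@]21C(=O)C[C@H]2OC[C@@H]1C2(C)C | intermediate
29 | CNP0268721.2, 3,6-epoxy-1-oxo-6,7:8,15-diseco-ent-kaur-16-en-7,20-olid-15-oic acid (3R,5R,8S,9R,10S,13R) | C=C(C(=O)O)[C@@H]1CC[C@@H]2[C@H](C1)C(=O)OC[C@]21C(=O)C[C@H]2OC[C@@H]1C2(C)C | target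

**Totals**
Total step count: 17. Longest linear sequence: 16 steps (steps 1–5 and 7–17). Step 6 is a one-step side branch.

**Steps most likely to fail**

Step 17. Hydroxide may open ring B faster than it attacks C15. The freed C20 hydroxymethyl ketone could then lose formaldehyde by retro-aldol. The C8 enolate may also be protonated on the wrong face, or the new α-centre may equilibrate.
- The fallback separates the two events and avoids hydroxide. It sets out from 27.
- Catalytic DBU in CH2Cl2 closes ring D, and 28 is now isolated.
- LiOCH2CH=CH2 in THF/allyl alcohol at −40 °C then carries out the retro-Claisen cleavage as an alcoholysis. Opening of ring B is here only a reversible transesterification, and allyl alcohol is the sole proton source. This gives the allyl ester of the target F1.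
- Pd(PPh3)4 and morpholine remove the allyl group under neutral conditions, and the route is rejoined at 29.

Step 10. Cycloaddition at the neopentyl carbon C9 may be slower than Lewis acid induced polymerisation of the diene. Forcing temperatures would erode facial selectivity.
- The fallback builds ring A bond by bond. It sets out from 17.
- Hosomi–Sakurai addition of allyltrimethylsilane (TiCl4, CH2Cl2, −78 °C) to the chelated alkylidene malonate unit attaches C11 and C12 to C9 on the face beside C1. This gives the C9-allyl lactone ester F2.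
- Deallylation as in step 11 gives the malonic half-acid F3, and heating gives the C9-allyl spirolactone F4.
- KN(SiMe3)2 and allyl bromide give the trans-8,9-diallyl lactone F5.
- Ring-closing metathesis with the second-generation Grubbs catalyst joins C12 to C13. The route is rejoined at 21 as its trans-fused C8 epimer, which serves equally well because step 12 flattens C8.

Step 13. The vinyl radical may be reduced before it cyclises. The C12 radical may rearrange through a cyclopropylcarbinyl radical to the bicyclo[2.2.2]octane. Tin radicals may also engage the enone.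
- The fallback replaces the radical by a two-electron closure. It sets out from 21.
- Alkylation under the conditions of step 12 with propargyl bromide gives the 8-propargyl lactone F6.
- Reductive enyne cyclisation follows (Pd2(dba)3·CHCl3, AcOH, Et3SiH, toluene, rt). It runs through hydropalladation of the alkyne, 5-exo carbopalladation of C12=C13 and silane capture of the C12–palladium bond.
- This delivers the exo-methylene bridge, and the route is rejoined at 24.

**Further compounds**
F1 | step 17 | allyl ester of 29 (allyl acrylate on C13, otherwise as the target) | C=CCOC(=O)C(=C)[C@@H]1CC[C@@H]2[C@H](C1)C(=O)OC[C@]21C(=O)C[C@H]2OC[C@@H]1C2(C)C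
F2 | step 10 | C9-allyl spirolactone allyl ester (C8 epimers) | C=CC[C@@H]2C(C(=O)OCC=C)C(=O)OC[C@]21C(=O)C=CC(C)(C)[C@H]1CO[Si](C)(C)C(C)(C)C
F3 | step 10 | malonic half-acid from F2 | C=CC[C@@H]2C(C(=O)O)C(=O)OC[C@]21C(=O)C=CC(C)(C)[C@H]1CO[Si](C)(C)C(C)(C)C
F4 | step 10 | C9-allyl spirolactone | C=CC[C@@H]2CC(=O)OC[C@]21C(=O)C=CC(C)(C)[C@H]1CO[Si](C)(C)C(C)(C)C
F5 | step 10 | trans-8,9-diallyl spirolactone | C=CC[C@@H]2[C@@H](CC=C)C(=O)OC[C@]21C(=O)C=CC(C)(C)[C@H]1CO[Si](C)(C)C(C)(C)C
F6 | step 13 | 8-propargyl lactone, C15 syn to H9 | C1C=CC[C@@H]2[C@@]1(CC#C)C(=O)OC[C@]21C(=O)C=CC(C)(C)[C@H]1CO[Si](C)(C)C(C)(C)C
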